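The seven-membered ring is disconnected at C6–C7. Its C6(O)–C7H2–C8(O)(CH3) segment is the imprint of an aldehyde joined to the terminal carbon of a 2-methylallyl unit. A Me2AlCl-promoted type 2 carbonyl-ene reaction therefore forms C6–C7, closes the trans-fused bicyclo[5.3.0]decane and sets C6 in one operation. It leaves a C8 methylene as the handle for the carbinol. The precursor is a cyclopentane with a formyl group on C5, trans to a 3-methylbut-3-enyl chain on quaternary C1, and a silyloxy group on C4. C1 derives from the (S)-citronellol methine by rhodium-carbenoid C–H insertion with retention; C4 and C5 are set by catalyst-controlled hydrogenation.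

Key step: step 11

**Numbering (kept for all intermediates):** C1 fusion carbon with CH3, C2=C3, C4 carbinol carbon with isopropyl, C5 fusion CH, C6 CH–O–acyl, C7 CH2, C8 C(OH)CH3, C9 and C10 CH2. β is the face of the C1 methyl group and α the face of H5. The target is 1β-CH3, 5α-H, 4β-OH/4α-iPr, 6α-acyloxy, 8β-OH/8α-CH3.

**Design points:**
- (a) The primary bromide made in step 1 is carried as the latent coupling site. No hydroxyl protecting group is needed, and no ester-cleaving base meets the β-silyloxy ester.
- (b) C4 carries SiEt3 and C6 later SiMe2tBu, so C4 can be released alone.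
- (c) The C4 oxygen is trans to the formyl group and cis to H5. The aldehyde therefore sits in its thermodynamic minimum and has no anti-periplanar elimination path.
- (d) The C8 carbinol is made by delivering carbon to a C8 ketone, because the open face is α and the target needs the methyl group on α.

**Stereocentres:** C1 in step 5 (retention), C5 in step 6, C6 in step 11, C8 in step 14, C4 in step 18. The C4 centre made in step 6 is temporary and is erased in step 16.

**Assumption (remark on the chemistry):** the facial course at C8 (step 14) is predicted from a twist-chair model of the trans-fused cycloheptanone. The sense of induction in step 6 is taken from the parent 2-alkoxycarbonylcyclopentanones.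

Step 1
Reactants: 1 (S)-citronellol
Product: 2 (S)-citronellyl bromide
Conditions: CBr4, PPh3, CH2Cl2, 0 °C
Reagents that add atoms: carbon tetrabromide, BrC(Br)(Br)Br
Why: Appel bromination replaces the primary hydroxyl by SN2 at C9 without touching the C1 stereocentre or the alkene, and the bromide then serves as a latent coupling site that needs no protecting group.

Step 2
Reactants: 2 (S)-citronellyl bromide
Product: 4 (4S)-6-bromo-4-methylhexanal, via ozonide 3 (not isolated)
Conditions: O3, CH2Cl2, −78 °C; then Me2S, −78 °C to rt
Reagents that add atoms: ozone, [O-][O+]=O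
Why: Ozonolysis with reductive work-up cleaves the only C=C bond to the aldehyde carbon that becomes C4, while the alkyl bromide and the stereocentre are inert to ozone.

Step 3
Reactants: 4 (4S)-6-bromo-4-methylhexanal; 5 ethyl diazoacetate
Product: 6 ethyl (6S)-8-bromo-6-methyl-3-oxooctanoate
Conditions: SnCl2 (10 mol %), CH2Cl2, rt
Reagents that add atoms: ethyl diazoacetate 5, CCOC(=O)C=[N+]=[N-]
Why: Roskamp homologation, in which SnCl2 activates the aldehyde, the diazo carbon adds and a 1,2-hydride shift with loss of N2 gives the β-keto ester, brings in C5 and C6.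

Step 4
Reactants: 6 ethyl (6S)-8-bromo-6-methyl-3-oxooctanoate
Product: 7 ethyl (6S)-8-bromo-2-diazo-6-methyl-3-oxooctanoate
Conditions: 4-acetamidobenzenesulfonyl azide (p-ABSA), Et3N, MeCN, 0 °C to rt
Reagents that add atoms: 4-acetamidobenzenesulfonyl azide, CC(=O)Nc1ccc(cc1)S(=O)(=O)N=[N+]=[N-]
Why: Regitz diazo transfer to the activated methylene of a β-keto ester runs under mild amine base, conditions under which the primary bromide is not displaced.

Step 5
Reactants: 7 ethyl (6S)-8-bromo-2-diazo-6-methyl-3-oxooctanoate
Product: 8 ethyl 2-(2-bromoethyl)-2-methyl-5-oxocyclopentane-1-carboxylate (C1: β-CH3, α-CH2CH2Br; C5 epimers equilibrating)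
Conditions: Rh2(OAc)4 (1 mol %), CH2Cl2, rt, slow addition of 7
Reagents that add atoms: none
Why: Rhodium-carbenoid intramolecular 1,5 C–H insertion favours the electron-rich tertiary C1–H, the only C–H bond that closes a cyclopentanone, and takes place with retention, so the citronellol methine becomes quaternary C1 with CH3 β and the bromoethyl arm α.

Step 6
Reactants: 8 bromo keto ester
Product: 9 ethyl (1R,2R,5R)-2-(2-bromoethyl)-5-hydroxy-2-methylcyclopentane-1-carboxylate (4α-OH; 5β-CO2Et; 1β-CH3)
Conditions: RuCl2[(R)-BINAP] (1 mol %), H2 (100 atm), CH2Cl2, 50 °C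
Reagents that add atoms: none
Why: In this Noyori asymmetric hydrogenation with dynamic kinetic resolution the C5 epimers interconvert through the enol, and the chelating (R)-BINAP ruthenium catalyst, which turns 2-alkoxycarbonylcyclopentanones into (1R,2R)-trans-hydroxy esters, should reduce only the 5β-ester epimer from the β face, setting C4 (α-OH) and C5 (α-H) by catalyst control because CH3 and CH2CH2Br at C1 are too alike to steer the reaction.

Step 7
Reactants: 9 trans-hydroxy ester
Product: 10 C4 triethylsilyl ether of 9 (4α-OSiEt3; 5β-CO2Et; 1β-CH3; 1α-CH2CH2Br)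
Conditions: Et3SiOTf, 2,6-lutidine, CH2Cl2, −78 to 0 °C
Reagents that add atoms: triethylsilyl triflate, CC[Si](CC)(CC)OS(=O)(=O)C(F)(F)F
Why: Silylation with a silyl triflate and a non-nucleophilic base spares the bromide and the base-sensitive β-hydroxy ester, and SiEt3 is chosen because it can later be removed beside the SiMe2tBu ether at C6.

Step 8
Reactants: 10 bromo silyl ether ester; 11 isopropenylmagnesium bromide
Product: 12 ethyl 2-methyl-2-(3-methylbut-3-enyl)-5-(triethylsilyloxy)cyclopentane-1-carboxylate (4α-OSiEt3; 5β-CO2Et; 1β-CH3; 1α-side chain)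
Conditions: Li2CuCl4 (5 mol %), THF/NMP, −20 to 0 °C
Reagents that add atoms: isopropenylmagnesium bromide 11, C=C(C)[Mg]Br
Why: Copper-catalysed Grignard–alkyl bromide cross-coupling (Kochi coupling) is faster than carbonyl addition, the more so as the ester is flanked by quaternary C1 and the C4 silyloxy carbon, and it adds C8, C7 and the methyl group to C9.

Step 9
Reactants: 12 ester
Product: 13 [2-methyl-2-(3-methylbut-3-enyl)-5-(triethylsilyloxy)cyclopentyl]methanol (5β-CH2OH; 4α-OSiEt3; 1β-CH3)
Conditions: iBu2AlH (3 equiv), CH2Cl2, −78 to 0 °C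
Reagents that add atoms: none
Why: Full hydride reduction of the ester to the primary alcohol is chosen over a partial reduction because it can neither stall nor over-run, and it leaves silyl ether, alkene and C5 unchanged.

Step 10
Reactants: 13 primary alcohol
Product: 14 2-methyl-2-(3-methylbut-3-enyl)-5-(triethylsilyloxy)cyclopentane-1-carbaldehyde (5β-CHO, trans to the 1α-side chain and to 4α-OSiEt3)
Conditions: Dess–Martin periodinane, NaHCO3, CH2Cl2, 0 °C to rt
Reagents that add atoms: none
Why: Dess–Martin oxidation under buffered conditions gives the aldehyde without β-elimination, and C5 is not at risk because the formyl group already lies trans to both the C4 silyloxy group and the C1 side chain, its thermodynamically preferred position.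

Step 11
Reactants: 14 aldehyde
Product: 15 trans-fused bicyclo[5.3.0]decanol (1β-CH3; 5α-H; 4α-OSiEt3; 6α-OH; C8 exocyclic methylene)
Conditions: Me2AlCl (1.5 equiv), CH2Cl2 (dilute), −78 to −20 °C
Reagents that add atoms: none
Why: Me2AlCl binds the formyl oxygen, C7 (the CH2 terminus of the 1,1-disubstituted alkene) attacks C6 while a hydrogen of the C8 methyl group migrates to oxygen in a six-centre array, and the alcohol–aluminium complex then loses methane, so that no protic acid is left to isomerise the new alkene. The closest known reaction type is the alkylaluminium-halide-promoted type 2 intramolecular carbonyl-ene cyclisation of 6-methylhept-6-enals to 3-methylenecycloheptanols. The seven-membered ring closes 7-exo-trig at the carbonyl group and endo at the alkene, so that C7 and C8 both become ring members and the former methyl carbon ends as the exocyclic methylene. C6 is the only new stereocentre and is controlled by the fixed trans pair C1/C5: the ring can only form trans-fused, and of the two aldehyde orientations that let oxygen reach the methyl hydrogen the one with O–Al on the α side next to H5 is preferred, because the other presses O–Al against the axial C1 methyl in a 1,3-diaxial contact, which gives the 6α-alcohol, cis to H5. The step needs cyclisation to outrun loss of the C4 silyloxy group, methyl transfer from aluminium and chloride capture at C8, which is secured by the low temperature, by the nucleophilic 1,1-disubstituted alkene held close through the trans-1,2 arrangement on the ring, and by the cis relation of H5 and the C4 oxygen, which offers no anti-periplanar elimination path.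

Step 12
Reactants: 15 ene alcohol
Product: 16 6α-tert-butyldimethylsilyl ether of 15 (4α-OSiEt3; C8 methylene)
Conditions: tBuMe2SiOTf, 2,6-lutidine, CH2Cl2, 0 °C
Reagents that add atoms: tert-butyldimethylsilyl triflate, CC(C)(C)[Si](C)(C)OS(=O)(=O)C(F)(F)F
Why: Silyl triflate silylation caps the hindered secondary C6 alcohol as an ether that is stable to ozone, organometallic reagents and amide base, is far more acid-stable than the C4 SiEt3 ether, and leaves under fluoride at the end.

Step 13
Reactants: 16 bis-silyl ether
Product: 18 C8 ketone (1β-CH3; 5α-H; 4α-OSiEt3; 6α-OSiMe2tBu), via ozonide 17 (not isolated)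
Conditions: O3, CH2Cl2, −78 °C; then Me2S, −78 °C to rt
Reagents that add atoms: ozone, [O-][O+]=O
Why: Ozonolysis with reductive work-up converts the only alkene into the C8 ketone and does not affect silyl ethers.

Step 14
Reactants: 18 C8 ketone; 19 methylmagnesium bromide
Product: 20 tertiary alcohol (8β-OH; 8α-CH3; 4α-OSiEt3; 6α-OSiMe2tBu)
Conditions: CeCl3 (anhydrous), THF, −78 °C
Reagents that add atoms: methylmagnesium bromide 19, C[Mg]Br
Why: Organocerium 1,2-addition is nucleophilic but barely basic, so the β-silyloxy ketone is neither enolised nor eliminated, and in the twist-chair of the trans-fused cycloheptanone, where C8 lies on the local twofold axis, the β face is screened by the axial C1 methyl, so methyl should enter from the α face and give 8α-CH3/8β-OH.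

Step 15
Reactants: 20 tertiary alcohol
Product: 21 diol (4α-OH; 8β-OH; 6α-OSiMe2tBu)
Conditions: pyridinium p-toluenesulfonate (cat.), MeOH/CH2Cl2, 0 °C to rt
Reagents that add atoms: none
Why: Acid-catalysed methanolysis distinguishes the two silyl ethers by their large difference in shielding at silicon, so only the C4 SiEt3 group is lost while the C6 SiMe2tBu ether and the tertiary alcohol remain.

Step 16
Reactants: 21 diol
Product: 22 C4 ketone (8β-OH; 6α-OSiMe2tBu; 5α-H)
Conditions: Dess–Martin periodinane, NaHCO3, CH2Cl2, 0 °C to rt
Reagents that add atoms: none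
Why: Dess–Martin oxidation converts the only secondary alcohol into the C4 ketone under near-neutral conditions, so that C5 does not epimerise, the C6 silyloxy group is not eliminated and the tertiary C8 alcohol is untouched.

Step 17
Reactants: 22 C4 ketone
Product: 24 C2=C3 enone (C4=O; 8β-OSiMe3; 6α-OSiMe2tBu; 5α-H), via bis-silyl enol ether 23 (not isolated)
Conditions: LiN(iPr)2 (3 equiv), Me3SiCl, THF, −78 to 0 °C; evaporation; Pd(OAc)2 (1.1 equiv), MeCN, rt
Reagents that add atoms: chlorotrimethylsilane, C[Si](C)(C)Cl
Why: In this Saegusa–Ito dehydrogenation kinetic deprotonation with in situ silyl trapping occurs at the unhindered C3 methylene rather than at the tertiary C5–H, the C8 alkoxide is capped as its SiMe3 ether in the same operation, and Pd(OAc)2 converts the enol ether into the enone by β-hydride elimination.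

Step 18
Reactants: 24 enone; 25 isopropylmagnesium chloride
Product: 26 tertiary allylic alcohol (4β-OH; 4α-iPr; C2=C3; 8β-OSiMe3; 6α-OSiMe2tBu)
Conditions: CeCl3 (anhydrous), THF, −78 to −20 °C
Reagents that add atoms: isopropylmagnesium chloride 25, CC(C)[Mg]Cl
Why: Organocerium 1,2-addition suppresses conjugate addition, enolisation and β-hydride reduction, and the reagent should approach C4 from the α face, syn to H5 and anti to the axial C1 methyl and the C5–C6 bond, which places isopropyl α and hydroxyl β.

Step 19
Reactants: 26 tertiary allylic alcohol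
Product: 27 triol (4β-OH; 6α-OH; 8β-OH; C2=C3)
Conditions: Bu4NF, THF, rt
Reagents that add atoms: none
Why: Fluoride-induced desilylation removes both silyl ethers under non-acidic conditions, as the ionisable tertiary allylic C4 alcohol requires.

Step 20
Reactants: 28 vanillic acid
Product: 29 4-acetoxy-3-methoxybenzoic acid
Conditions: Ac2O, pyridine, rt; then H2O
Reagents that add atoms: acetic anhydride, CC(=O)OC(C)=O
Why: Acetylation masks the phenol, the only competing nucleophile of the acid, and any mixed anhydride is hydrolysed on aqueous work-up.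

Step 21
Reactants: 27 triol; 29 4-acetoxy-3-methoxybenzoic acid
Product: 30 6α-(4-acetoxy-3-methoxybenzoyl) ester of 27
Conditions: dicyclohexylcarbodiimide, DMAP, CH2Cl2, rt
Reagents that add atoms: 4-acetoxy-3-methoxybenzoic acid 29, COc1cc(C(=O)O)ccc1OC(C)=O
Why: Steglich esterification acylates the single secondary alcohol at C6 with retention, since the tertiary alcohols at C4 and C8 are too hindered to react with the acylpyridinium intermediate.

Step 22
Reactants: 30 acetyl-protected ester
Product: 31 target CNP0113302.1
Conditions: pyrrolidine, CH2Cl2, 0 °C to rt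
Reagents that add atoms: none
Why: Chemoselective aminolysis cleaves the activated aryl acetate far faster than the hindered secondary-alkyl aroate, and the mild non-acidic medium spares the allylic tertiary alcohol.

**Compound list**

1 | (S)-citronellol, (3S)-3,7-dimethyloct-6-en-1-ol | OCC[C@@H](C)CCC=C(C)C | starting material
2 | (S)-citronellyl bromide, (6S)-8-bromo-2,6-dimethyloct-2-ene | BrCC[C@@H](C)CCC=C(C)C | intermediate
3 | ozonide, 3-[(3S)-5-bromo-3-methylpentyl]-5,5-dimethyl-1,2,4-trioxolane | BrCC[C@@H](C)CCC1OOC(C)(C)O1 | intermediate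
4 | (4S)-6-bromo-4-methylhexanal | BrCC[C@@H](C)CCC=O | intermediate
5 | ethyl diazoacetate | CCOC(=O)C=[N+]=[N-] | starting material
6 | ethyl (6S)-8-bromo-6-methyl-3-oxooctanoate | BrCC[C@@H](C)CCC(=O)CC(=O)OCC | intermediate
7 | ethyl (6S)-8-bromo-2-diazo-6-methyl-3-oxooctanoate | BrCC[C@@H](C)CCC(=O)C(=[N+]=[N-])C(=O)OCC | intermediate
8 | bromo keto ester (C1: β-CH3, α-CH2CH2Br; C5 epimers equilibrating) | CCOC(=O)C1C(=O)CC[C@]1(C)CCBr | intermediate
9 | trans-hydroxy ester (4α-OH; 5β-CO2Et; 1β-CH3) | CCOC(=O)[C@H]1[C@H](O)CC[C@]1(C)CCBr | intermediate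
10 | C4 triethylsilyl ether of 9 | CCOC(=O)[C@H]1[C@H](O[Si](CC)(CC)CC)CC[C@]1(C)CCBr | intermediate
11 | isopropenylmagnesium bromide | C=C(C)[Mg]Br | starting material
12 | ester with 3-methylbut-3-enyl chain (4α-OSiEt3; 5β-CO2Et; 1β-CH3) | CCOC(=O)[C@H]1[C@H](O[Si](CC)(CC)CC)CC[C@]1(C)CCC(C)=C | intermediate
13 | primary alcohol (5β-CH2OH) | OC[C@H]1[C@H](O[Si](CC)(CC)CC)CC[C@]1(C)CCC(C)=C | intermediate
14 | aldehyde, ene precursor (5β-CHO; 4α-OSiEt3; 1β-CH3; 1α-side chain) | O=C[C@H]1[C@H](O[Si](CC)(CC)CC)CC[C@]1(C)CCC(C)=C | intermediate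
15 | ene product (6α-OH; C8 methylene; 4α-OSiEt3; trans-fused) | O[C@H]2CC(=C)CC[C@@]3(C)CC[C@@H](O[Si](CC)(CC)CC)[C@H]23 | intermediate
16 | 6α-OSiMe2tBu ether of 15 | CC(C)(C)[Si](C)(C)O[C@H]2CC(=C)CC[C@@]3(C)CC[C@@H](O[Si](CC)(CC)CC)[C@H]23 | intermediate
17 | spiro-ozonide at C8 | CC(C)(C)[Si](C)(C)O[C@H]2CC4(OOCO4)CC[C@@]3(C)CC[C@@H](O[Si](CC)(CC)CC)[C@H]23 | intermediate
18 | C8 ketone | CC(C)(C)[Si](C)(C)O[C@H]2CC(=O)CC[C@@]3(C)CC[C@@H](O[Si](CC)(CC)CC)[C@H]23 | intermediate
19 | methylmagnesium bromide | C[Mg]Br | starting material
20 | tertiary alcohol (8β-OH; 8α-CH3) | CC(C)(C)[Si](C)(C)O[C@H]2C[C@](C)(O)CC[C@@]3(C)CC[C@@H](O[Si](CC)(CC)CC)[C@H]23 | intermediate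
21 | diol (4α-OH; 8β-OH) | CC(C)(C)[Si](C)(C)O[C@H]2C[C@](C)(O)CC[C@@]3(C)CC[C@@H](O)[C@H]23 | intermediate
22 | C4 ketone | CC(C)(C)[Si](C)(C)O[C@H]2C[C@](C)(O)CC[C@@]3(C)CCC(=O)[C@H]23 | intermediate
23 | C3=C4 trimethylsilyl enol ether, 8β-OSiMe3 | CC(C)(C)[Si](C)(C)O[C@H]2C[C@](C)(O[Si](C)(C)C)CC[C@@]3(C)CC=C(O[Si](C)(C)C)[C@H]23 | intermediate
24 | C2=C3 enone, 8β-OSiMe3 | CC(C)(C)[Si](C)(C)O[C@H]2C[C@](C)(O[Si](C)(C)C)CC[C@@]3(C)C=CC(=O)[C@H]23 | intermediate
25 | isopropylmagnesium chloride | CC(C)[Mg]Cl | starting material
26 | tertiary allylic alcohol (4β-OH; 4α-iPr) | CC(C)(C)[Si](C)(C)O[C@H]2C[C@](C)(O[Si](C)(C)C)CC[C@@]3(C)C=C[C@@](O)(C(C)C)[C@H]23 | intermediate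
27 | triol (4β-OH; 6α-OH; 8β-OH) | O[C@H]2C[C@](C)(O)CC[C@@]3(C)C=C[C@@](O)(C(C)C)[C@H]23 | intermediate
28 | vanillic acid | COc1cc(C(=O)O)ccc1O | starting material
29 | 4-acetoxy-3-methoxybenzoic acid | COc1cc(C(=O)O)ccc1OC(C)=O | intermediate
30 | 6α-(4-acetoxy-3-methoxybenzoyl) ester | COc1cc(C(=O)O[C@H]2C[C@](C)(O)CC[C@@]3(C)C=C[C@@](O)(C(C)C)[C@H]23)ccc1OC(C)=O | intermediate
31 | CNP0113302.1 | COc1cc(C(=O)O[C@H]2C[C@](C)(O)CC[C@@]3(C)C=C[C@@](O)(C(C)C)[C@H]23)ccc1O | target

Total step count: 22.
Longest linear sequence: 21 (steps 1–19, 21 and 22).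

**Steps most likely to fail**

1. **Step 11 (key step).**
   - Risk: closure of the seven-membered ring may be slower than loss of the C4 silyloxy group, methyl transfer from aluminium to the aldehyde, or chloride capture of the positive charge developing at C8. The facial selectivity at C6 may also be eroded.
   - Fallback: replace hydrogen transfer by loss of silicon, an intramolecular Hosomi–Sakurai allylation with a far more nucleophilic alkene.
   - It sets out from bromide 10. Li2CuCl4-catalysed coupling with [1-(trimethylsilylmethyl)vinyl]magnesium bromide F1, made from commercial 2-bromoallyltrimethylsilane and Mg in THF, would give allylsilane ester F2.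
   - Reduction with iBu2AlH to alcohol F3 and Dess–Martin oxidation to aldehyde F4 follow the conditions of steps 9 and 10.
   - BF3·OEt2 in CH2Cl2 at −78 °C then forms the same C6–C7 bond with loss of the silyl group, and the route is rejoined at 15.

2. **Step 6.**
   - Risk: hydrogen uptake may be slow beside the quaternary centre, or the catalyst may discriminate poorly between the C5 epimers.
   - Fallback: ask the reagent for C4 only and set C5 afterwards by equilibration.
   - It sets out from 8. An (R)-selective NADPH-dependent ketoreductase (iPrOH as reductant, aqueous buffer pH 7, 30 °C) should give the 4α-alcohol. It is expected as the cis-hydroxy ester F5, the usual outcome of enzymatic reduction of 2-oxocycloalkanecarboxylates.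
   - F5 is carried through the conditions of steps 7–10 via silyl ether F6, coupled ester F7 and alcohol F8 to cis-aldehyde F9.
   - Catalytic DBU in CH2Cl2 at 0 °C then moves the formyl group away from both the silyloxy group and the side chain into the all-trans arrangement, which rejoins the route at 14.

3. **Step 14.**
   - Risk: the facial selectivity of methyl transfer may be weak or inverted, or enolisation may be followed by loss of the C6 silyloxy group.
   - Fallback: deliver oxygen instead of carbon to C8. An oxidant follows the same steric bias but leaves the opposite configuration at C8, so this sequence serves exactly when step 14 does not.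
   - It sets out from alkene 16, so step 13 is skipped. mCPBA with NaHCO3 in CH2Cl2 would give spiro-epoxide F10, and LiBHEt3 in THF opens it at the CH2 terminus, which rejoins the route at 20.

**Further compounds**

F1 | step 11 | [1-(trimethylsilylmethyl)vinyl]magnesium bromide | C=C(C[Si](C)(C)C)[Mg]Br
F2 | step 11 | allylsilane ester | CCOC(=O)[C@H]1[C@H](O[Si](CC)(CC)CC)CC[C@]1(C)CCC(=C)C[Si](C)(C)C
F3 | step 11 | alcohol | OC[C@H]1[C@H](O[Si](CC)(CC)CC)CC[C@]1(C)CCC(=C)C[Si](C)(C)C
F4 | step 11 | aldehyde | O=C[C@H]1[C@H](O[Si](CC)(CC)CC)CC[C@]1(C)CCC(=C)C[Si](C)(C)C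
F5 | step 6 | cis-hydroxy ester (4α-OH; 5α-CO2Et) | CCOC(=O)[C@@H]1[C@H](O)CC[C@]1(C)CCBr
F6 | step 6 | silyl ether | CCOC(=O)[C@@H]1[C@H](O[Si](CC)(CC)CC)CC[C@]1(C)CCBr
F7 | step 6 | coupled ester | CCOC(=O)[C@@H]1[C@H](O[Si](CC)(CC)CC)CC[C@]1(C)CCC(C)=C
F8 | step 6 | alcohol | OC[C@@H]1[C@H](O[Si](CC)(CC)CC)CC[C@]1(C)CCC(C)=C
F9 | step 6 | cis-aldehyde (5α-CHO) | O=C[C@@H]1[C@H](O[Si](CC)(CC)CC)CC[C@]1(C)CCC(C)=C
F10 | step 14 | spiro-epoxide (8β-O; 8α-CH2) | CC(C)(C)[Si](C)(C)O[C@H]2C[C@]4(OC4)CC[C@@]3(C)CC[C@@H](O[Si](CC)(CC)CC)[C@H]23
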